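## Retrosynthetic overview

1. The quinone is unveiled last from a 2,5-dimethoxyphenyl ring with (NH4)2Ce(NO3)6. Before that the senecioate is placed on the free (S)-alcohol (Steglich), and the furan comes from a 2,5-dihydrofuran by DDQ dehydrogenation.
2. Key disconnection: furan C2–C3 together with the C3=C4 double bond. The dihydrofuran is made from the open-chain ketone ArCH2–O–CH2–C(=O)–CH(OTBS)CH2CH=CMe2 and the one carbon of Me3SiCHN2 by alkylidene carbene 1,5 C–H insertion.
3. Feature used: in the furan ring (O1, C2 carrying the aryl ring that becomes the quinone, C3–H, C4 carrying the side chain, C5–H), C2 lies between O1 and the aryl ring. In the benzyl ether precursor its C–H bond is therefore benzylic and next to oxygen, the best C–H bond for a carbene placed on C3.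
4. The ketone comes from a Weinreb amide and ArCH2OCH2Li (tin–lithium exchange). The single stereocentre is bought as methyl (S)-glycidate, opened at C3 by the 2-methylprop-1-enyl Grignard reagent under CuI catalysis.
5. Ring order: the benzene ring is bought; the furan ring is the only ring closed (as the dihydrofuran in step 6, aromatised in step 7); the benzene ring is oxidised to the quinone in step 10.

Key step: step 6

Remark on the chemistry: tributyl(iodomethyl)stannane is treated as a purchased reagent, and the two quinone oxygens formed in step 10 are taken to come from water.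

## Route

Step 1
Reactants: 1 methyl (S)-glycidate; 2 2-methylprop-1-enylmagnesium bromide
Product: 3 methyl (S)-2-hydroxy-5-methylhex-4-enoate
Conditions: CuI (10 mol %), THF, −40 → −20 °C; then aq NH4Cl
Reagents that add atoms: none
Why: Copper-catalysed Grignard opening of the terminal epoxide by SN2 attack at the unsubstituted C3 gives the α-hydroxy ester with the prenyl chain in place; C2 is not a reacting centre, so the (S) configuration of 1 is carried over, and at this temperature the epoxide is opened faster than the ester is attacked.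

Step 2
Reactants: 3 methyl (S)-2-hydroxy-5-methylhex-4-enoate
Product: 4 methyl (S)-2-(tert-butyldimethylsilyloxy)-5-methylhex-4-enoate
Conditions: TBSCl, imidazole, DMF, rt
Reagents that add atoms: tert-butyldimethylsilyl chloride (TBSCl), CC(C)(C)[Si](C)(C)Cl
Why: Imidazole-promoted silylation of a secondary alcohol (Corey protocol) gives a base-stable silyl ether without breaking any bond at the stereocentre.

Step 3
Reactants: 4 methyl (S)-2-(tert-butyldimethylsilyloxy)-5-methylhex-4-enoate
Product: 5 (S)-2-(tert-butyldimethylsilyloxy)-N-methoxy-N,5-dimethylhex-4-enamide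
Conditions: MeNH(OMe)·HCl, i-PrMgCl, THF, −20 → 0 °C; then aq NH4Cl
Reagents that add atoms: N,O-dimethylhydroxylamine hydrochloride, CNOC.Cl
Why: Direct ester-to-Weinreb-amide conversion by the chloromagnesium amide formed in the flask, an acyl substitution that should leave the α-silyloxy stereocentre unchanged at low temperature.

Step 4
Reactants: 6 2,5-dimethoxybenzyl alcohol; 7 tributyl(iodomethyl)stannane
Product: 9 tributyl[(2,5-dimethoxybenzyloxy)methyl]stannane, via sodium (2,5-dimethoxyphenyl)methanolate 8 (not isolated)
Conditions: NaH, THF/DMF, 0 °C; then 7, 0 °C → rt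
Reagents that add atoms: none
Why: Williamson ether synthesis in which the sodium alkoxide displaces iodide from the unhindered CH2 of the iodomethylstannane by SN2, the standard way to α-alkoxymethylstannanes.

Step 5
Reactants: 9 tributyl[(2,5-dimethoxybenzyloxy)methyl]stannane; 5 (S)-2-(tert-butyldimethylsilyloxy)-N-methoxy-N,5-dimethylhex-4-enamide
Product: 11 (S)-3-(tert-butyldimethylsilyloxy)-1-(2,5-dimethoxybenzyloxy)-6-methylhept-5-en-2-one, via [(2,5-dimethoxybenzyloxy)methyl]lithium 10 (not isolated)
Conditions: n-BuLi, THF, −78 °C; then 5, −78 °C; then aq NH4Cl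
Reagents that add atoms: none
Why: Tin–lithium exchange gives the α-alkoxymethyllithium, which is stable to Wittig rearrangement at −78 °C and adds only once to the Weinreb amide because the chelated tetrahedral adduct lasts until the quench (Weinreb ketone synthesis), the stereocentre not being deprotonated at this temperature.

Step 6
Reactants: 11 (S)-3-(tert-butyldimethylsilyloxy)-1-(2,5-dimethoxybenzyloxy)-6-methylhept-5-en-2-one; 12 trimethylsilyldiazomethane
Product: 16 4-[(S)-1-(tert-butyldimethylsilyloxy)-4-methylpent-3-enyl]-2-(2,5-dimethoxyphenyl)-2,5-dihydrofuran (both C2 epimers), via lithio(trimethylsilyl)diazomethane 13 (not isolated), via diazoalkene 14 (not isolated), via alkylidene carbene 15 (not isolated)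
Conditions: n-BuLi, THF, −78 °C (12 → 13); then 11, −78 → 0 °C; then aq NH4Cl
Reagents that add atoms: none
Why: Lithiated Me3SiCHN2 13 adds to the ketone of 11 at −78 °C, the adduct loses Me3SiOLi in a Peterson-type elimination to give diazoalkene 14, and loss of N2 on warming leaves alkylidene carbene 15 on the carbon that becomes furan C3. The singlet carbene inserts into a C–H bond of the benzylic ether CH2 five atoms away, which makes the C2–C3 bond while the former carbonyl carbon ends as C4 of the C3=C4 double bond; this is the known formation of 2,5-dihydrofurans from α-alkoxy ketones by alkylidene carbene 1,5 C–H insertion. The one ring of the step (O1–C2–C3–C4–C5) is closed by carbon–carbon bond formation in this 1,5 insertion. C2 is a new stereocentre formed without control (both epimers are expected), which is harmless because step 7 makes it planar, and the (S) carbinol carbon lies outside the reacting atoms and keeps its configuration. The step needs chemoselectivity for this insertion over addition of the carbene to the trisubstituted side-chain alkene, over 1,2-shift to an alkyne and over enolisation of the ketone by the basic reagent. The C2–H bond is activated by both the O1 lone pair and the electron-rich aryl ring and leads to an unstrained five-membered ring, whereas alkene addition would give a strained bicyclo[3.1.0]hex-1-ene and the only other C–H bond in a 1,5 relation is vinylic; fast nucleophilic addition at −78 °C limits enolisation.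

Step 7
Reactants: 16 4-[(S)-1-(tert-butyldimethylsilyloxy)-4-methylpent-3-enyl]-2-(2,5-dimethoxyphenyl)-2,5-dihydrofuran
Product: 17 4-[(S)-1-(tert-butyldimethylsilyloxy)-4-methylpent-3-enyl]-2-(2,5-dimethoxyphenyl)furan
Conditions: DDQ (1.1 equiv), toluene, rt
Reagents that add atoms: none
Why: Dehydrogenation of a 2,5-dihydrofuran to the furan by DDQ, which takes hydride from C2 (benzylic, allylic and next to O1) before the C5 proton is lost, so both C2 epimers converge on one aromatic product while the silyl ether and the (S) centre stay untouched.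

Step 8
Reactants: 17 4-[(S)-1-(tert-butyldimethylsilyloxy)-4-methylpent-3-enyl]-2-(2,5-dimethoxyphenyl)furan
Product: 18 (S)-1-[5-(2,5-dimethoxyphenyl)furan-3-yl]-4-methylpent-3-en-1-ol
Conditions: Bu4NF, THF, 0 °C → rt
Reagents that add atoms: none
Why: Fluoride cleaves the Si–O bond (silyl ether deprotection) and leaves the C–O bond at the stereocentre intact, so the (S) configuration is retained.

Step 9
Reactants: 18 (S)-1-[5-(2,5-dimethoxyphenyl)furan-3-yl]-4-methylpent-3-en-1-ol; 19 3-methylbut-2-enoic acid
Product: 20 (S)-1-[5-(2,5-dimethoxyphenyl)furan-3-yl]-4-methylpent-3-enyl 3-methylbut-2-enoate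
Conditions: DCC, DMAP (cat.), CH2Cl2, 0 °C → rt
Reagents that add atoms: none
Why: Steglich esterification acylates the alcohol oxygen under neutral conditions that suit the acid-sensitive furylic alcohol, with retention at the stereocentre because its C–O bond is not broken.

Step 10
Reactants: 20 (S)-1-[5-(2,5-dimethoxyphenyl)furan-3-yl]-4-methylpent-3-enyl 3-methylbut-2-enoate
Product: 21 (S)-1-[5-(3,6-dioxocyclohexa-1,4-dien-1-yl)furan-3-yl]-4-methylpent-3-enyl 3-methylbut-2-enoate (CNP0314322.1)
Conditions: (NH4)2Ce(NO3)6, MeCN/H2O, 0 °C, short reaction time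
Reagents that add atoms: water, O
Why: Oxidative demethylation of a 1,4-dimethoxyarene to the p-benzoquinone by tetravalent cerium (two one-electron oxidations, attack of water at the two methoxy-bearing ring carbons and loss of two molecules of methanol), the dimethoxyarene being the most easily oxidised part of 20 and the cold, brief exposure sparing the furan, the alkenes and the ester.

## Compound list

1 | methyl (S)-glycidate | COC(=O)[C@@H]1CO1 | starting material
2 | 2-methylprop-1-enylmagnesium bromide | CC(C)=C[Mg]Br | starting material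
3 | methyl (S)-2-hydroxy-5-methylhex-4-enoate | COC(=O)[C@@H](O)CC=C(C)C | intermediate
4 | methyl (S)-2-(tert-butyldimethylsilyloxy)-5-methylhex-4-enoate | COC(=O)[C@@H](O[Si](C)(C)C(C)(C)C)CC=C(C)C | intermediate
5 | (S)-2-(tert-butyldimethylsilyloxy)-N-methoxy-N,5-dimethylhex-4-enamide | CON(C)C(=O)[C@@H](O[Si](C)(C)C(C)(C)C)CC=C(C)C | intermediate
6 | 2,5-dimethoxybenzyl alcohol | COc1ccc(OC)c(CO)c1 | starting material
7 | tributyl(iodomethyl)stannane | CCCC[Sn](CCCC)(CCCC)CI | starting material
8 | sodium (2,5-dimethoxyphenyl)methanolate | COc1ccc(OC)c(C[O-])c1.[Na+] | intermediate (not isolated)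
9 | tributyl[(2,5-dimethoxybenzyloxy)methyl]stannane | CCCC[Sn](CCCC)(CCCC)COCc1cc(OC)ccc1OC | intermediate
10 | [(2,5-dimethoxybenzyloxy)methyl]lithium | [Li]COCc1cc(OC)ccc1OC | intermediate (not isolated)
11 | (S)-3-(tert-butyldimethylsilyloxy)-1-(2,5-dimethoxybenzyloxy)-6-methylhept-5-en-2-one | COc1ccc(OC)c(COCC(=O)[C@@H](O[Si](C)(C)C(C)(C)C)CC=C(C)C)c1 | intermediate
12 | trimethylsilyldiazomethane | C[Si](C)(C)C=[N+]=[N-] | starting material
13 | lithio(trimethylsilyl)diazomethane | [Li]C(=[N+]=[N-])[Si](C)(C)C | intermediate (not isolated)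
14 | (S)-3-(tert-butyldimethylsilyloxy)-1-diazo-2-[(2,5-dimethoxybenzyloxy)methyl]-6-methylhepta-1,5-diene (diazoalkene) | COc1ccc(OC)c(COCC(=C=[N+]=[N-])[C@@H](O[Si](C)(C)C(C)(C)C)CC=C(C)C)c1 | intermediate (not isolated)
15 | (S)-3-(tert-butyldimethylsilyloxy)-2-[(2,5-dimethoxybenzyloxy)methyl]-6-methylhepta-1,5-dien-1-ylidene (alkylidene carbene) | COc1ccc(OC)c(COCC(=[C])[C@@H](O[Si](C)(C)C(C)(C)C)CC=C(C)C)c1 | intermediate (not isolated)
16 | 4-[(S)-1-(tert-butyldimethylsilyloxy)-4-methylpent-3-enyl]-2-(2,5-dimethoxyphenyl)-2,5-dihydrofuran (both C2 epimers) | CC(C)=CC[C@H](O[Si](C)(C)C(C)(C)C)C1=CC(c2cc(OC)ccc2OC)OC1 | intermediate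
17 | 4-[(S)-1-(tert-butyldimethylsilyloxy)-4-methylpent-3-enyl]-2-(2,5-dimethoxyphenyl)furan | CC(C)=CC[C@H](O[Si](C)(C)C(C)(C)C)c1coc(-c2cc(OC)ccc2OC)c1 | intermediate
18 | (S)-1-[5-(2,5-dimethoxyphenyl)furan-3-yl]-4-methylpent-3-en-1-ol | CC(C)=CC[C@H](O)c1coc(-c2cc(OC)ccc2OC)c1 | intermediate
19 | 3-methylbut-2-enoic acid | CC(C)=CC(=O)O | starting material
20 | (S)-1-[5-(2,5-dimethoxyphenyl)furan-3-yl]-4-methylpent-3-enyl 3-methylbut-2-enoate | CC(C)=CC[C@H](OC(=O)C=C(C)C)c1coc(-c2cc(OC)ccc2OC)c1 | intermediate
21 | (S)-1-[5-(3,6-dioxocyclohexa-1,4-dien-1-yl)furan-3-yl]-4-methylpent-3-enyl 3-methylbut-2-enoate (CNP0314322.1) | CC(C)=CC[C@H](OC(=O)C=C(C)C)c1coc(C2=CC(=O)C=CC2=O)c1 | target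

## Step count and risks

Total step count: 10.
Longest linear sequence: 9 steps (steps 1, 2, 3, 5, 6, 7, 8, 9, 10, from methyl (S)-glycidate); step 4 is a one-step side branch.

The three steps most likely to fail:

**1. Step 6.** The carbene may add to the trisubstituted side-chain alkene faster than it inserts into the benzylic ether C–H bond. The basic diazomethane anion may also merely enolise the ketone, which would return material with eroded configuration.
Fallback: close the furan at the O1–C2 bond by cycloisomerisation of an alkynyl oxirane. It sets out from Weinreb amide 5 and comes back to the route at furan 17, so step 7 is not needed. Commercial 2-ethynyl-1,4-dimethoxybenzene is deprotonated with n-BuLi in THF at −78 °C to lithium (2,5-dimethoxyphenyl)acetylide F1. Acylation of F1 by 5 should give (S)-4-(tert-butyldimethylsilyloxy)-1-(2,5-dimethoxyphenyl)-7-methyloct-6-en-1-yn-3-one F2. Corey–Chaykovsky reaction of the ketone with dimethylsulfonium methylide (Me3SI, KN(SiMe3)2, THF, −10 °C) should give 2-[(S)-1-(tert-butyldimethylsilyloxy)-4-methylpent-3-enyl]-2-[(2,5-dimethoxyphenyl)ethynyl]oxirane F3 as both epimers at the oxirane carbon. AuCl3 (5 mol %) in MeCN at rt should then isomerise the alkynyl oxirane to 17: the oxirane oxygen attacks the aryl-bearing alkyne carbon, the oxirane opens, and proton loss aromatises the ring.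

**2. Step 10.** The tetravalent cerium oxidant may also attack the electron-rich 2-arylfuran (ring opening, oxidative dimerisation). The acidic aqueous medium may ionise the furylic ester C–O bond, which would erode the stereocentre.
Fallback: form the quinone by oxidation of a 4-methoxyphenol with a trivalent iodine reagent, before the ester is in place. It sets out from furan 17 and comes back at target 21. NaSEt in DMF at about 110 °C should cleave one aryl methyl ether of 17 (the phenoxide formed protects the second). This would give 2-{4-[(S)-1-(tert-butyldimethylsilyloxy)-4-methylpent-3-enyl]furan-2-yl}-4-methoxyphenol F4 and its regioisomer 3-{4-[(S)-1-(tert-butyldimethylsilyloxy)-4-methylpent-3-enyl]furan-2-yl}-4-methoxyphenol F5, used together because both lead to the same quinone. PhI(OAc)2 in MeCN/H2O at 0 °C should oxidise them to 2-{4-[(S)-1-(tert-butyldimethylsilyloxy)-4-methylpent-3-enyl]furan-2-yl}-1,4-benzoquinone F6. HF·pyridine in THF at 0 °C should remove the silyl group to give 2-{4-[(S)-1-hydroxy-4-methylpent-3-enyl]furan-2-yl}-1,4-benzoquinone F7. Steglich esterification of F7 with acid 19 (DCC, DMAP, CH2Cl2) then gives 21.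

**3. Step 9.** Acylation of the hindered furylic alcohol may be slow, so that the activated acid rearranges to the N-acylurea. The senecioyl unit may also lose conjugation through a vinylketene and give the 3-methylbut-3-enoate.
Fallback: build the C=C bond of the ester after the acylation. It sets out from alcohol 18 and comes back at ester 20. Esterification of 18 with diethylphosphonoacetic acid (DCC, DMAP cat., CH2Cl2), an unhindered acid that cannot deconjugate, should give (S)-1-[5-(2,5-dimethoxyphenyl)furan-3-yl]-4-methylpent-3-enyl 2-(diethoxyphosphoryl)acetate F8. Horner–Wadsworth–Emmons olefination of F8 with acetone (NaH, THF, 0 °C → rt) should then give 20.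

## Further compounds

F1 | step 6 | lithium (2,5-dimethoxyphenyl)acetylide | [Li]C#Cc1cc(OC)ccc1OC
F2 | step 6 | (S)-4-(tert-butyldimethylsilyloxy)-1-(2,5-dimethoxyphenyl)-7-methyloct-6-en-1-yn-3-one | COc1ccc(OC)c(C#CC(=O)[C@@H](O[Si](C)(C)C(C)(C)C)CC=C(C)C)c1
F3 | step 6 | 2-[(S)-1-(tert-butyldimethylsilyloxy)-4-methylpent-3-enyl]-2-[(2,5-dimethoxyphenyl)ethynyl]oxirane (both epimers at the oxirane carbon) | COc1ccc(OC)c(C#CC2(CO2)[C@@H](O[Si](C)(C)C(C)(C)C)CC=C(C)C)c1
F4 | step 10 | 2-{4-[(S)-1-(tert-butyldimethylsilyloxy)-4-methylpent-3-enyl]furan-2-yl}-4-methoxyphenol | CC(C)=CC[C@H](O[Si](C)(C)C(C)(C)C)c1coc(-c2cc(OC)ccc2O)c1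
F5 | step 10 | 3-{4-[(S)-1-(tert-butyldimethylsilyloxy)-4-methylpent-3-enyl]furan-2-yl}-4-methoxyphenol | CC(C)=CC[C@H](O[Si](C)(C)C(C)(C)C)c1coc(-c2cc(O)ccc2OC)c1
F6 | step 10 | 2-{4-[(S)-1-(tert-butyldimethylsilyloxy)-4-methylpent-3-enyl]furan-2-yl}-1,4-benzoquinone | CC(C)=CC[C@H](O[Si](C)(C)C(C)(C)C)c1coc(C2=CC(=O)C=CC2=O)c1
F7 | step 10 | 2-{4-[(S)-1-hydroxy-4-methylpent-3-enyl]furan-2-yl}-1,4-benzoquinone | CC(C)=CC[C@H](O)c1coc(C2=CC(=O)C=CC2=O)c1
F8 | step 9 | (S)-1-[5-(2,5-dimethoxyphenyl)furan-3-yl]-4-methylpent-3-enyl 2-(diethoxyphosphoryl)acetate | CC(C)=CC[C@H](OC(=O)CP(=O)(OCC)OCC)c1coc(-c2cc(OC)ccc2OC)c1
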